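Each half of the C2-symmetric target is disconnected at the C3–C4 bond of ring A. The route rests on one structural feature: C3, the cyclopropane carbon that is bonded to C4, carries that bond on the same side as the C1–C10 bond, so an unfunctionalised cyclopropyl substituent on C10 of ring B can be stitched to a bromine-bearing C4 of the exocyclic C4=C5 alkene by palladium-catalysed C(sp3)–H alkenylation. This single operation closes ring A, makes C3–C4 and fixes C1 and C3. The precursor is a ring B diene with 10-methyl, 10-cyclopropyl, 9-OTBS, C8 masked as a dioxolane, bromine on C4 cis to C10 and a saturated ester arm on C15; the halves are finally joined twice at C7–C11.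

Key step: step 13

Remarks on the chemistry
- Numbering (per half, used for all intermediates): cyclopropane C1–C2–C3; ring A C3–C4=C5–C10–C1; ring B C5–C6=C7–C8–C9–C10; C14 = methyl on C10; C15 = CH2 on C4; C11, C12, C13 = quaternary carbon, ester carbon and methyl on C7. Primed atoms belong to the other half; in a monomer the arm on C15 is C15H2–C11'H(C13'H3)–C12'O2Me. TBS = tert-butyldimethylsilyl.
- In the target the C9 oxygen is cis to the C14 methyl and trans to C1, and the cyclopropane CH2 (C2) is syn to C14. The first relationship is set by a stereospecific 1,2-shift (step 7), the second in the key step.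
- Assumption: 1 is purchased (otherwise one dehydrogenation from 1,4-dioxaspiro[4.5]decan-8-one). 14 is used as the racemate, so C11' is carried as a mixture of both epimers; this centre is planar in 21 and 22 and is set in step 17.
- The descriptor at C10 changes from R (8–12) to S (13 onward) only because substituent priorities change; the geometry is unchanged.

Step 1
Reactants: 1 1,4-dioxaspiro[4.5]dec-6-en-8-one
Product: 2 7-iodo-1,4-dioxaspiro[4.5]dec-6-en-8-one
Conditions: I2, pyridine, CH2Cl2, 0 → 23 °C
Reagents that add atoms: iodine, II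
Why: α-Iodination of the enone by pyridine conjugate addition, iodination of the enolate and elimination places iodine on the α-carbon (the future C10) and creates no stereocentre.

Step 2
Reactants: 2 7-iodo-1,4-dioxaspiro[4.5]dec-6-en-8-one
Product: 3 7-methyl-1,4-dioxaspiro[4.5]dec-6-en-8-one
Conditions: MeZnCl, PdCl2(dppf) (3 mol %; dppf = 1,1'-bis(diphenylphosphino)ferrocene), THF, 23 → 50 °C
Reagents that add atoms: methylzinc chloride, C[Zn]Cl
Why: Negishi coupling of an α-iodoenone with an alkylzinc halide installs the C14 methyl on the alkene carbon without touching the ketal.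

Step 3
Reactants: 3 7-methyl-1,4-dioxaspiro[4.5]dec-6-en-8-one
Product: 4 (8R)-7-methyl-1,4-dioxaspiro[4.5]dec-6-en-8-ol
Conditions: (S)-1-methyl-3,3-diphenyltetrahydro-1H,3H-pyrrolo[1,2-c][1,3,2]oxazaborole (10 mol %), BH3·SMe2, THF, −30 °C
Reagents that add atoms: none
Why: Corey–Bakshi–Shibata reduction in which the α-methylated alkene flank is the large group, so the (S)-oxazaborolidine delivers hydride to the face that gives the 8R carbinol (C5 in target numbering), the centre from which C9 and C10 are later derived.

Step 4
Reactants: 4 (8R)-7-methyl-1,4-dioxaspiro[4.5]dec-6-en-8-ol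
Product: 5 syn-epoxy alcohol (5R,9R,10R)
Conditions: VO(acac)2 (2 mol %), t-BuOOH, CH2Cl2, 0 → 23 °C
Reagents that add atoms: tert-butyl hydroperoxide, CC(C)(C)OO
Why: Hydroxyl-directed vanadium-catalysed epoxidation of the cyclic allylic alcohol delivers oxygen to the alkene face syn to the hydroxyl, which sets C9 and C10 relative to C5.

Step 5
Reactants: 5 syn-epoxy alcohol (5R,9R,10R)
Product: 6 epoxy ketone (9R,10S)
Conditions: Dess–Martin periodinane, NaHCO3, CH2Cl2, 0 → 23 °C
Reagents that add atoms: none
Why: Buffered Dess–Martin oxidation converts the secondary alcohol into the α,β-epoxy ketone without opening the epoxide or the ketal and leaves C9 and C10 untouched.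

Step 6
Reactants: 6 epoxy ketone (9R,10S)
Product: 7 tertiary cyclopropyl epoxy alcohol (5S,9R,10S)
Conditions: cPrMgBr, CeCl3, THF, −78 °C
Reagents that add atoms: cyclopropylmagnesium bromide, Br[Mg]C1CC1
Why: Cerium-mediated Grignard 1,2-addition to the α,β-epoxy ketone occurs anti to the epoxide oxygen (polar Felkin–Anh control by the α-C–O bond) and without enolisation, so the new C5 centre carries OH cis and cyclopropyl trans to the epoxide.

Step 7
Reactants: 7 tertiary cyclopropyl epoxy alcohol (5S,9R,10S)
Product: 8 (6R,7R)-7-cyclopropyl-6-hydroxy-7-methyl-1,4-dioxaspiro[4.5]decan-8-one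
Conditions: BF3·OEt2, CH2Cl2, −78 °C
Reagents that add atoms: none
Why: Semipinacol rearrangement of the syn-2,3-epoxy alcohol in which the epoxide opens at tertiary C10 and the antiperiplanar cyclopropyl group shifts from C5 with inversion at C10, so cyclopropyl ends trans and the C14 methyl cis to the retained C9 hydroxyl (stereospecific transfer) while C5 becomes the ketone.

Step 8
Reactants: 8 (6R,7R)-7-cyclopropyl-6-hydroxy-7-methyl-1,4-dioxaspiro[4.5]decan-8-one
Product: 9 TBS ether of 8
Conditions: TBSOTf, 2,6-lutidine, CH2Cl2, −78 → 0 °C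
Reagents that add atoms: tert-butyldimethylsilyl trifluoromethanesulfonate, CC(C)(C)[Si](C)(C)OS(=O)(=O)C(F)(F)F
Why: Silyl triflate silylation protects the hindered secondary alcohol and affects no stereocentre.

Step 9
Reactants: 9 TBS ether of 8
Product: 11 (6R,7R)-6-(TBS-oxy)-7-cyclopropyl-7-methyl-1,4-dioxaspiro[4.5]dec-9-en-8-one, via trimethylsilyl enol ether 10 (not isolated)
Conditions: LiN(iPr)2, Me3SiCl, THF, −78 °C; then Pd(OAc)2, MeCN, 23 °C
Reagents that add atoms: none
Why: Saegusa–Ito dehydrogenation through the only possible enol ether (C10 is quaternary) introduces the C6=C7 double bond regiospecifically.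

Step 10
Reactants: 11 (6R,7R)-6-(TBS-oxy)-7-cyclopropyl-7-methyl-1,4-dioxaspiro[4.5]dec-9-en-8-one
Product: 12 dibromomethyl carbinol (both C5 epimers)
Conditions: CH2Br2, LiN(iPr)2, THF, −78 °C; AcOH
Reagents that add atoms: dibromomethane, BrCBr
Why: 1,2-Addition of (dibromomethyl)lithium, generated in the presence of the non-enolisable hindered enone, gives the tertiary carbinol whose new C5 centre is erased in step 11.

Step 11
Reactants: 12 dibromomethyl carbinol (both C5 epimers)
Product: 13 (6R,7S)-dibromomethylidene diene
Conditions: Ph2S[OC(CF3)2Ph]2 (Martin sulfurane), CH2Cl2, 0 → 23 °C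
Reagents that add atoms: none
Why: Martin sulfurane dehydration of the tertiary alcohol can only remove the acidic CHBr2 hydrogen, because C6 is sp2 and C10 is quaternary, and so gives the C5=CBr2 alkene.

Step 12
Reactants: 13 (6R,7S)-dibromomethylidene diene; 14 methyl 3-bromo-2-methylpropanoate
Product: 16 (Z)-bromoalkylidene precursor, via alkylzinc bromide 15 (not isolated)
Conditions: 14, Zn dust, I2 (5 mol %), DMA, 60 °C; then 13, PdCl2(DPEphos) (5 mol %; DPEphos = bis(2-diphenylphosphinophenyl) ether), THF, 23 → 45 °C
Reagents that add atoms: none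
Why: Site-selective Negishi monoalkylation of a 1,1-dibromoalkene, in which zerovalent palladium inserts into the C–Br bond trans to the quaternary C10 (the one flanked only by C6–H), places the arm cis to C6 and leaves bromine cis to C10 (Z alkene).

Step 13
Reactants: 16 (Z)-bromoalkylidene precursor
Product: 17 ring A-closed tricyclic diene ketal (1R,3S,9R,10S)
Conditions: Pd(OAc)2 (10 mol %), PCy3·HBF4 (20 mol %), CsOPiv (1.5 equiv), mesitylene (0.02 M), 110 °C
Reagents that add atoms: none
Why: Zerovalent palladium (formed in situ from Pd(OAc)2 and PCy3) inserts into the C4–Br bond, bromide is exchanged for pivalate, and the bound pivalate removes the C3 hydrogen that is syn to C10 in a concerted metalation–deprotonation, giving a six-membered palladacycle (Pd, C4, C5, C10, C1, C3) that collapses by C–C reductive elimination. The closest known reaction type is the pivalate-assisted intramolecular C(sp3)–H alkenylation with alkenyl bromides under zerovalent palladium, which together with the corresponding arylation is established for cyclopropane C–H bonds. Ring A closes as a five-membered ring by extrusion of palladium from the six-membered palladacycle, formally a 5-exo closure at the cyclopropyl carbon with retention at C3. C3 and C1 become stereocentres: the fusion must be cis because only a hydrogen syn to the C1–C10 bond can reach palladium, and their sense relative to C10 follows from which diastereotopic CH2 group reacts, the preferred palladacycle turning the spectator CH2 (C2) toward the small C14 methyl and the C1–H toward the crowded C9(OTBS)/C8 dioxolane flank. The step needs site selectivity for the cyclopropyl methylene over the C14 methyl, secured by the more acidic cyclopropyl C–H bond and by PCy3, which favours the six-membered palladacycle over the five-membered one that would lead to a cyclobutene, and it needs the CH2 selection just described, which a matched chiral phosphine can reinforce. Because C8 is a ketal and the arm is a saturated ester, no enolisable ketone, Heck acceptor or vinylogous acyl bromide is present to compete.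

Step 14
Reactants: 17 ring A-closed tricyclic diene ketal (1R,3S,9R,10S)
Product: 18 α-bromo ester of 17 (both C11' epimers)
Conditions: LiN(iPr)2, THF, −78 °C; then CBr4
Reagents that add atoms: carbon tetrabromide, BrC(Br)(Br)Br
Why: Electrophilic bromination of the lithium ester enolate, the only enolisable site while C8 is a ketal, gives the tertiary α-bromo ester as an inconsequential mixture of epimers at C11'.

Step 15
Reactants: 18 α-bromo ester of 17 (both C11' epimers)
Product: 19 tricyclic dienone with 9-O-TBS
Conditions: pyridinium p-toluenesulfonate (20 mol %), acetone–H2O (10:1), 45 °C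
Reagents that add atoms: water, O
Why: Acid-catalysed hydrolysis of the dienylic dioxolane passes through a doubly vinylogous oxocarbenium ion and is driven by conjugation of the new C8 ketone, under conditions too mild to cleave the silyl ether or the tertiary bromide.

Step 16
Reactants: 19 tricyclic dienone with 9-O-TBS
Product: 20 7-iodo dienone
Conditions: I2, pyridine, CH2Cl2, 0 → 23 °C
Reagents that add atoms: iodine, II
Why: α-Iodination of the dienone by the pyridine addition–iodination–elimination sequence functionalises C7, the only enone α-carbon bearing hydrogen, with a base too weak to eliminate HBr from the arm or to epimerise C9.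

Step 17
Reactants: 20 7-iodo dienone (two molecules)
Product: 23 bis-TBS ether of cycloshizukaol A, via monomeric zinc ester enolate 21 (not isolated), via open-chain dimer zinc enolate 22 (not isolated)
Conditions: Zn dust (Me3SiCl-activated), THF, 0 °C; then slow addition to Pd2(dba)3 (5 mol %), P(t-Bu)3 (10 mol %), THF, 40 °C, 5 mM
Reagents that add atoms: none
Why: Reformatsky–Negishi α-alkenylation in which zinc inserts into the tertiary C–Br bond, the zinc ester enolate couples with the C7–I bond of a second molecule under zerovalent palladium, and the same event within 22 closes the 12-membered ring (the s-trans C4=C5–C6=C7 diene forbids closure within one monomer); each quaternary C11 is set at C–C reductive elimination, the second under the constraint of the C2-symmetric macrocycle and the first only by the modest bias of the C8/C9 flank, so mismatched open-chain material is expected to end as separable oligomer.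

Step 18
Reactants: 23 bis-TBS ether of cycloshizukaol A
Product: 24 cycloshizukaol A
Conditions: HF·pyridine, THF–pyridine, 0 → 23 °C
Reagents that add atoms: none
Why: Fluoride cleavage of the two secondary silyl ethers under buffered, non-basic conditions liberates the 9-hydroxyls without epimerising the α-ketol or touching the esters.

Compound list
1 | 1,4-dioxaspiro[4.5]dec-6-en-8-one (ketone = C5, alkene = C10=C9, ketal = C8) | O=C1C=CC2(CC1)OCCO2 | starting material
2 | 7-iodo-1,4-dioxaspiro[4.5]dec-6-en-8-one | O=C1C(I)=CC2(CC1)OCCO2 | intermediate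
3 | 7-methyl-1,4-dioxaspiro[4.5]dec-6-en-8-one | CC1=CC2(CCC1=O)OCCO2 | intermediate
4 | (8R)-7-methyl-1,4-dioxaspiro[4.5]dec-6-en-8-ol | CC1=CC2(CC[C@H]1O)OCCO2 | intermediate
5 | syn-epoxy alcohol, (5R,9R,10R) in target numbering: 9,10-epoxide of 4 with the epoxide oxygen cis to the C5 hydroxyl | C[C@]12O[C@H]1C3(OCCO3)CC[C@H]2O | intermediate
6 | epoxy ketone, (9R,10S): C5 ketone, 9,10-epoxide, C8 dioxolane | C[C@]12O[C@H]1C3(OCCO3)CCC2=O | intermediate
7 | tertiary cyclopropyl epoxy alcohol, (5S,9R,10S): OH cis and cyclopropyl trans to the epoxide oxygen | C[C@]12O[C@H]1C3(OCCO3)CC[C@]2(O)C4CC4 | intermediate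
8 | (6R,7R)-7-cyclopropyl-6-hydroxy-7-methyl-1,4-dioxaspiro[4.5]decan-8-one (OH cis to methyl) | C[C@@]1(C2CC2)[C@@H](O)C2(OCCO2)CCC1=O | intermediate
9 | (6R,7R)-6-(tert-butyldimethylsilyloxy)-7-cyclopropyl-7-methyl-1,4-dioxaspiro[4.5]decan-8-one | C[C@@]1(C2CC2)[C@@H](O[Si](C)(C)C(C)(C)C)C2(OCCO2)CCC1=O | intermediate
10 | trimethylsilyl enol ether of 9 (C5–O–SiMe3, C5=C6), formed in the flask | C[C@@]1(C2CC2)[C@@H](O[Si](C)(C)C(C)(C)C)C2(OCCO2)CC=C1O[Si](C)(C)C | intermediate
11 | (6R,7R)-6-(tert-butyldimethylsilyloxy)-7-cyclopropyl-7-methyl-1,4-dioxaspiro[4.5]dec-9-en-8-one | C[C@@]1(C2CC2)[C@@H](O[Si](C)(C)C(C)(C)C)C2(OCCO2)C=CC1=O | intermediate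
12 | (6R,7R)-6-(tert-butyldimethylsilyloxy)-7-cyclopropyl-8-(dibromomethyl)-7-methyl-1,4-dioxaspiro[4.5]dec-9-en-8-ol, both epimers at the carbinol carbon | C[C@@]1(C2CC2)[C@@H](O[Si](C)(C)C(C)(C)C)C2(OCCO2)C=CC1(O)C(Br)Br | intermediate
13 | tert-butyl{[(6R,7S)-7-cyclopropyl-8-(dibromomethylidene)-7-methyl-1,4-dioxaspiro[4.5]dec-9-en-6-yl]oxy}dimethylsilane | C[C@@]1(C2CC2)[C@@H](O[Si](C)(C)C(C)(C)C)C2(OCCO2)C=CC1=C(Br)Br | intermediate
14 | methyl 3-bromo-2-methylpropanoate (racemic) | COC(=O)C(C)CBr | starting material
15 | (3-methoxy-2-methyl-3-oxopropyl)zinc bromide, formed in the flask | COC(=O)C(C)C[Zn]Br | intermediate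
16 | methyl (4Z)-4-bromo-4-[(6R,7S)-6-(tert-butyldimethylsilyloxy)-7-cyclopropyl-7-methyl-1,4-dioxaspiro[4.5]dec-9-en-8-ylidene]-2-methylbutanoate (Br cis to C10; both C11' epimers); precursor of the key step | C[C@@]1(C2CC2)[C@@H](O[Si](C)(C)C(C)(C)C)C2(OCCO2)C=C/C1=C(/Br)CC(C)C(=O)OC | intermediate
17 | ring A-closed tricycle, (1R,3S,9R,10S): C4=C5 and C6=C7 diene, cis-fused cyclopropane with C2 syn to the C14 methyl, C8 dioxolane, 9-O-TBS, arm CH2CH(CH3)CO2Me on C4 (both C11' epimers); product of the key step | COC(=O)C(C)CC1=C2C=CC3(OCCO3)[C@H](O[Si](C)(C)C(C)(C)C)[C@@]2(C)[C@@H]2C[C@H]12 | intermediate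
18 | 17 with bromine on C11' (arm CH2C(Br)(CH3)CO2Me; both epimers) | COC(=O)C(C)(Br)CC1=C2C=CC3(OCCO3)[C@H](O[Si](C)(C)C(C)(C)C)[C@@]2(C)[C@@H]2C[C@H]12 | intermediate
19 | (1R,3S,9R,10S)-tricyclic 4,6-dien-8-one with 9-O-TBS and the α-bromo ester arm on C4 | COC(=O)C(C)(Br)CC1=C2C=CC(=O)[C@H](O[Si](C)(C)C(C)(C)C)[C@@]2(C)[C@@H]2C[C@H]12 | intermediate
20 | 19 with iodine on C7 | COC(=O)C(C)(Br)CC1=C2C=C(I)C(=O)[C@H](O[Si](C)(C)C(C)(C)C)[C@@]2(C)[C@@H]2C[C@H]12 | intermediate
21 | bromozinc ester enolate of 20 (Reformatsky reagent), formed in the flask | COC(O[Zn]Br)=C(C)CC1=C2C=C(I)C(=O)[C@H](O[Si](C)(C)C(C)(C)C)[C@@]2(C)[C@@H]2C[C@H]12 | intermediate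
22 | open-chain dimer after the first C7–C11 bond (11R): one half keeps C7–I, the other the bromozinc ester enolate arm; formed in the flask | COC(O[Zn]Br)=C(C)CC1=C2C=C(C(=O)[C@H](O[Si](C)(C)C(C)(C)C)[C@@]2(C)[C@@H]2C[C@H]12)[C@](C)(C(=O)OC)CC1=C2C=C(I)C(=O)[C@H](O[Si](C)(C)C(C)(C)C)[C@@]2(C)[C@@H]2C[C@H]12 | intermediate
23 | 9,9'-bis-O-TBS cycloshizukaol A, (1R,3S,9R,10S,11R) in each half | COC(=O)[C@]1(C)CC2=C3C=C(C(=O)[C@H](O[Si](C)(C)C(C)(C)C)[C@@]3(C)[C@@H]3C[C@H]23)[C@](C)(C(=O)OC)CC2=C3C=C1C(=O)[C@H](O[Si](C)(C)C(C)(C)C)[C@@]3(C)[C@@H]1C[C@H]21 | intermediate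
24 | cycloshizukaol A, (1R,3S,9R,10S,11R) in each half | COC(=O)[C@]1(C)CC2=C3C=C(C(=O)[C@H](O)[C@@]3(C)[C@@H]3C[C@H]23)[C@](C)(C(=O)OC)CC2=C3C=C1C(=O)[C@H](O)[C@@]3(C)[C@@H]1C[C@H]21 | target

Total step count: 18. Longest linear sequence: 18 steps (1 → 24); 14 enters in step 12.

Steps most likely to fail

1. Step 13. What may go wrong: the alkenylpalladium intermediate may discriminate poorly between the two diastereotopic cyclopropyl CH2 groups, or be diverted into activation of the C14 methyl or into protodebromination. Fallback, setting out from 6 and coming back at 17: ring A and the cyclopropane are built together by an enyne cycloisomerisation instead of C–H activation. Vinylmagnesium bromide with CeCl3 adds to 6 anti to the epoxide to give the vinyl carbinol F1. BF3·OEt2 then induces the semipinacol shift of the vinyl group to give the 10-vinyl hydroxy ketone F2, which is silylated (TBSOTf, 2,6-lutidine) to the silyl ether F3 and dehydrogenated with 2-iodoxybenzoic acid to the enone F4. Ethynylmagnesium bromide with CeCl3 adds to the C5 ketone to give the propargylic alcohol F5, which is acetylated through its lithium alkoxide (n-BuLi, Ac2O) to the propargylic acetate F6. PtCl2 (5 mol %, toluene, 80 °C) effects the Ohloff–Rautenstrauch cycloisomerisation of this hex-5-en-1-yn-3-yl acetate: a 1,2-acyloxy shift is followed by carbene cyclopropanation of the C10 vinyl group, under the same C10 bias as in step 13, and gives the tricyclic dienyl acetate F7. MeLi followed by PhNTf2 converts it into the dienyl triflate F8, and Negishi coupling of F8 with 15 (PdCl2(dppf)) gives 17.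

2. Step 17. What may go wrong: chain growth may outrun ring closure, and facial control at C11 in the first, intermolecular coupling may be low, so that part of the open-chain material cannot close to the C2-symmetric ring. Fallback, setting out from 18 and 20 and coming back at 22: the two C7–C11 bonds are made in separate operations. Zinc insertion into the ketal-protected bromo ester 18 gives the Reformatsky reagent F9, which is freed from excess zinc and cross-coupled with 20 (Pd2(dba)3, P(t-Bu)3). This forms only the first C7–C11 bond and gives the open-chain dimer F10, whose C11 epimers are separated at this stage. Hydrolysis of the remaining dioxolane (pyridinium p-toluenesulfonate, wet acetone) gives the bis-dienone F11, and I2/pyridine iodinates its only free C7 to give the iodo bromo dimer F12. Zinc insertion into F12 regenerates 22, which is cyclised by zerovalent palladium under high dilution to 23.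

3. Step 11. What may go wrong: the activated tertiary allylic alcohol may ionise and undergo allylic transposition or a 1,2-shift instead of losing the CHBr2 hydrogen, or the elimination may stall because the tetrasubstituted dibromoalkene is strained. Fallback, setting out from 11 and coming back at 13: direct Ramirez dibromo-olefination of the enone with the ylide preformed from CBr4, PPh3 and zinc dust in CH2Cl2, then heated with 11 in toluene. This replaces addition–dehydration by a Wittig-type olefination and passes through no new isolable compound.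

Further compounds
F1 | step 13 | vinyl carbinol: 5-vinyl analogue of 7, (5S,9R,10S) | C[C@]12O[C@H]1C3(OCCO3)CC[C@]2(O)C=C
F2 | step 13 | 10-vinyl hydroxy ketone: (6R,7R)-7-ethenyl-6-hydroxy-7-methyl-1,4-dioxaspiro[4.5]decan-8-one | C[C@@]1(C=C)[C@@H](O)C2(OCCO2)CCC1=O
F3 | step 13 | silyl ether of F2 | C[C@@]1(C=C)[C@@H](O[Si](C)(C)C(C)(C)C)C2(OCCO2)CCC1=O
F4 | step 13 | enone: 9,10-didehydro derivative of F3 (C6=C7 in target numbering) | C[C@@]1(C=C)[C@@H](O[Si](C)(C)C(C)(C)C)C2(OCCO2)C=CC1=O
F5 | step 13 | propargylic alcohol: ethynyl adduct of F4 at C5 (both epimers) | C[C@@]1(C=C)[C@@H](O[Si](C)(C)C(C)(C)C)C2(OCCO2)C=CC1(O)C#C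
F6 | step 13 | propargylic acetate of F5 | C[C@@]1(C=C)[C@@H](O[Si](C)(C)C(C)(C)C)C2(OCCO2)C=CC1(OC(C)=O)C#C
F7 | step 13 | tricyclic dienyl acetate: skeleton of 17 with OAc on C4 in place of the arm | CC(=O)OC1=C2C=CC3(OCCO3)[C@H](O[Si](C)(C)C(C)(C)C)[C@@]2(C)[C@@H]2C[C@H]12
F8 | step 13 | tricyclic dienyl triflate: as F7 with OSO2CF3 on C4 | FC(F)(F)S(=O)(=O)OC1=C2C=CC3(OCCO3)[C@H](O[Si](C)(C)C(C)(C)C)[C@@]2(C)[C@@H]2C[C@H]12
F9 | step 17 | Reformatsky reagent: bromozinc ester enolate of 18 | COC(O[Zn]Br)=C(C)CC1=C2C=CC3(OCCO3)[C@H](O[Si](C)(C)C(C)(C)C)[C@@]2(C)[C@@H]2C[C@H]12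
F10 | step 17 | open-chain dimer (11R): dienone half with α-bromo ester arm, C7 bonded to C11 of the ketal-protected half | COC(=O)C(C)(Br)CC1=C2C=C(C(=O)[C@H](O[Si](C)(C)C(C)(C)C)[C@@]2(C)[C@@H]2C[C@H]12)[C@](C)(C(=O)OC)CC1=C2C=CC3(OCCO3)[C@H](O[Si](C)(C)C(C)(C)C)[C@@]2(C)[C@@H]2C[C@H]12
F11 | step 17 | bis-dienone: F10 after hydrolysis of the dioxolane | COC(=O)C(C)(Br)CC1=C2C=C(C(=O)[C@H](O[Si](C)(C)C(C)(C)C)[C@@]2(C)[C@@H]2C[C@H]12)[C@](C)(C(=O)OC)CC1=C2C=CC(=O)[C@H](O[Si](C)(C)C(C)(C)C)[C@@]2(C)[C@@H]2C[C@H]12
F12 | step 17 | iodo bromo dimer: F11 with iodine on the free C7 | COC(=O)C(C)(Br)CC1=C2C=C(C(=O)[C@H](O[Si](C)(C)C(C)(C)C)[C@@]2(C)[C@@H]2C[C@H]12)[C@](C)(C(=O)OC)CC1=C2C=C(I)C(=O)[C@H](O[Si](C)(C)C(C)(C)C)[C@@]2(C)[C@@H]2C[C@H]12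
F0 | step 11 | none | none
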